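Ring A (chroman-2-one numbering) is the problem: five substituents, three phenolic oxygens (C5, C7, C8a) that need different fates, and an acyl group that must end up on C8, not C6. The route therefore assembles ring A last, around the finished C4 stereocentre, by a cyclobutenone–siloxyalkyne benzannulation. In one operation it forms C4a–C8a and C5–C6 and closes the arene with C8a–OH free, C5–O silylated, C7–O ethylated and the C8 ketone masked as a dioxolane. The precursors are an enantioenriched siloxyalkyne carrying C4 and a 3-ethoxy-4-substituted cyclobutenone; lactonisation onto the single free phenol then fixes the regiochemistry.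

Key step: step 8

Assumption: the (R)-bisphosphine written in step 2 is taken to deliver the (S)-adduct 5; should the sense of induction prove opposite, the (S)-ligand is used and nothing else changes.

Step 1
Reactants: 1 4-(benzyloxy)benzaldehyde; 2 Meldrum's acid (2,2-dimethyl-1,3-dioxane-4,6-dione)
Product: 3 5-[4-(benzyloxy)benzylidene]-2,2-dimethyl-1,3-dioxane-4,6-dione
Conditions: pyrrolidine (cat.), AcOH (cat.), toluene, rt
Reagents that add atoms: none
Why: Knoevenagel condensation of the strongly C–H acidic Meldrum's acid with an aryl aldehyde; the doubly activated alkylidene is a much better conjugate acceptor than a cinnamate ester for step 2.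

Step 2
Reactants: 3 5-[4-(benzyloxy)benzylidene]-2,2-dimethyl-1,3-dioxane-4,6-dione; 4 (trimethylsilyl)acetylene
Product: 5 5-{(1S)-1-[4-(benzyloxy)phenyl]-3-(trimethylsilyl)prop-2-yn-1-yl}-2,2-dimethyl-1,3-dioxane-4,6-dione
Conditions: 4 (excess), Rh(acac)(C2H4)2 (5 mol %), (R)-3,5-xylyl-MeO-BIPHEP [(R)-(6,6'-dimethoxybiphenyl-2,2'-diyl)bis[bis(3,5-dimethylphenyl)phosphine], 5.5 mol %], 1,4-dioxane/H2O, rt
Reagents that add atoms: none
Why: Rhodium-catalysed asymmetric conjugate alkynylation of an arylidene Meldrum's acid: a monovalent rhodium acetylide inserts the electron-poor alkene inside the chiral bisphosphine pocket and protonolysis releases the adduct, so the future C4 centre (S) is set by ligand-controlled enantioface selection, while the silyl cap suppresses alkyne dimerisation.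

Step 3
Reactants: 5 5-{(1S)-1-[4-(benzyloxy)phenyl]-3-(trimethylsilyl)prop-2-yn-1-yl}-2,2-dimethyl-1,3-dioxane-4,6-dione
Product: 7 (3R)-3-[4-(benzyloxy)phenyl]pent-4-ynoic acid, via silylalkyne acid 6 (not isolated)
Conditions: DMF/H2O (10:1), 100 °C; then K2CO3 (2.5 equiv), MeOH, rt; aq. HCl to pH 3
Reagents that add atoms: water, O
Why: Hydrolytic opening of the Meldrum's acid ring with loss of acetone, followed by thermal decarboxylation of the malonic acid, should give the monoacid, and carbonate in methanol then cleaves the C(sp)–Si bond at room temperature without touching the propargylic centre (the descriptor changes from S to R only because the bare ethynyl group ranks below aryl).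

Step 4
Reactants: 7 (3R)-3-[4-(benzyloxy)phenyl]pent-4-ynoic acid
Product: 9 triisopropylsilyl (3S)-3-[4-(benzyloxy)phenyl]-5-[(triisopropylsilyl)oxy]pent-4-ynoate, via ynolate dianion 8 (not isolated)
Conditions: LiN(SiMe3)2 (3.1 equiv), THF, −78 °C; anhydrous t-BuOOH (1.05 equiv), −78 → 0 °C; then iPr3SiOTf (2.3 equiv), −78 → 0 °C; pentane/aq. NaHCO3 work-up, NEt3-deactivated silica
Reagents that add atoms: tert-butyl hydroperoxide, CC(C)(C)OO; triisopropylsilyl trifluoromethanesulfonate, CC(C)[Si](OS(=O)(=O)C(F)(F)F)(C(C)C)C(C)C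
Why: Siloxyalkyne synthesis from a terminal alkyne by ynolate oxidation: LiOOtBu transfers oxygen to the lithium acetylide and the bulky silyl triflate silylates the ynolate on oxygen; carrying the carboxyl group as its lithium salt keeps the α-CH2 from being enolised (an ester would compete with the alkyne for the base), and the same reagent caps it as the silyl ester.

Step 5
Reactants: 10 ethyl 3-oxo-5-phenylpentanoate
Product: 11 ethyl 2-[2-(2-phenylethyl)-1,3-dioxolan-2-yl]acetate
Conditions: HOCH2CH2OH (3 equiv), TsOH·H2O (cat.), toluene, reflux, Dean–Stark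
Reagents that add atoms: ethylene glycol, OCCO
Why: Acid-catalysed ketalisation with azeotropic removal of water; the future C8 ketone is carried at its final oxidation level in a form that adds no stereocentre, so no later oxidation and no acid-labile benzylic carbinol are needed.

Step 6
Reactants: 11 ethyl 2-[2-(2-phenylethyl)-1,3-dioxolan-2-yl]acetate
Product: 12 potassium 2-[2-(2-phenylethyl)-1,3-dioxolan-2-yl]acetate
Conditions: KOH (1.0 equiv), EtOH/H2O, 40 °C; evaporate, dry azeotropically with toluene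
Reagents that add atoms: potassium hydroxide, [K+].[OH-]
Why: Ester saponification; isolating the dry potassium salt means the ketal never meets free mineral acid and allows acyl chloride formation without HCl in step 7.

Step 7
Reactants: 12 potassium 2-[2-(2-phenylethyl)-1,3-dioxolan-2-yl]acetate; 13 ethoxyacetylene
Product: 16 3-ethoxy-4-[2-(2-phenylethyl)-1,3-dioxolan-2-yl]cyclobut-2-en-1-one (racemic), via acyl chloride 14 (not isolated), via ketene 15 (not isolated)
Conditions: (COCl)2 (1.05 equiv), pyridine (cat.), Et2O, 0 °C → rt; then 13 (3 equiv), NEt3 (1.3 equiv, slow addition), Et2O, 0 °C → rt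
Reagents that add atoms: none
Why: Dehydrochlorination of the acyl chloride gives an aldoketene that undergoes [2+2] cycloaddition with the ynol ether, the nucleophilic CH terminus of ethoxyacetylene bonding to the ketene carbonyl carbon, so that OEt ends on C3 and the ketene substituent on C4 of the cyclobutenone; the bulky substituent slows ketene dimerisation, and chloride loss from the acyl chloride is far faster than β-elimination of a ketal oxygen.

Step 8
Reactants: 9 triisopropylsilyl (3S)-3-[4-(benzyloxy)phenyl]-5-[(triisopropylsilyl)oxy]pent-4-ynoate; 16 3-ethoxy-4-[2-(2-phenylethyl)-1,3-dioxolan-2-yl]cyclobut-2-en-1-one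
Product: 21 triisopropylsilyl (3S)-3-[4-(benzyloxy)phenyl]-3-{4-ethoxy-2-hydroxy-3-[2-(2-phenylethyl)-1,3-dioxolan-2-yl]-6-[(triisopropylsilyl)oxy]phenyl}propanoate, via vinylketene 17 (not isolated), via vinylcyclobutenone 18 (not isolated), via dienylketene 19 (not isolated), via cyclohexadienone 20 (not isolated)
Conditions: 16 (1.5 equiv), toluene, argon, 80 °C then 110 °C
Reagents that add atoms: none
Why: Danheiser benzannulation: 16 opens on heating (4π electrocyclic) to vinylketene 17, and the alkyne carbon of 9 that carries the C4 chain, made nucleophilic by the silyloxy group, attacks the ketene carbonyl carbon to give [2+2] adduct 18 with the new C4a–C8a and C5–C6 bonds. Reversible 4π opening of 18 gives dienylketene 19, which closes ring A as a six-membered carbocycle by thermal 6π electrocyclisation (C8–C8a) to dienone 20 and enolises to phenol 21. The closest known reaction type is the formation of resorcinol monosilyl ethers from cyclobutenones and triisopropylsiloxyalkynes, including alkynes branched at the propargylic carbon. No stereocentre is created: the transient sp3 ring carbons of 16, 18 and 20 all end as arene carbons, and C4 is a spectator with no acidic or ionisable pathway under neutral heating. The step needs regioselectivity only, and the matched polarity of ketene and ynol ether secures it: the ketene oxygen becomes C8a–OH next to C4a, the silyloxy group lands on C5, and the substitution pattern of 16 places H on C6, OEt on C7 and the dioxolane carbon on C8.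

Step 9
Reactants: 21 triisopropylsilyl (3S)-3-[4-(benzyloxy)phenyl]-3-{4-ethoxy-2-hydroxy-3-[2-(2-phenylethyl)-1,3-dioxolan-2-yl]-6-[(triisopropylsilyl)oxy]phenyl}propanoate
Product: 23 (4S)-4-[4-(benzyloxy)phenyl]-7-ethoxy-8-(3-phenylpropanoyl)-5-[(triisopropylsilyl)oxy]chroman-2-one, via keto acid 22 (not isolated)
Conditions: TsOH·H2O (0.2 equiv), H2O (5 equiv), toluene/THF, 70 °C
Reagents that add atoms: water, O
Why: Aqueous acid hydrolyses the aryl dioxolane through an arene-stabilised oxocarbenium ion and the silyl ester, and acid-catalysed lactonisation then closes the six-membered aryl lactone on C8a–OH, the only free phenol (C5–O is still silylated, so the 6-acyl isomer cannot form); aryl silyl, benzyl and ethyl ethers and the C4 centre should be inert, and any lactone already formed during step 8 converges here.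

Step 10
Reactants: 23 (4S)-4-[4-(benzyloxy)phenyl]-7-ethoxy-8-(3-phenylpropanoyl)-5-[(triisopropylsilyl)oxy]chroman-2-one
Product: 24 (4S)-4-[4-(benzyloxy)phenyl]-7-ethoxy-5-hydroxy-8-(3-phenylpropanoyl)chroman-2-one
Conditions: Bu4NF (1.2 equiv), AcOH (1.2 equiv), THF, 0 °C
Reagents that add atoms: none
Why: Fluoride cleavage of the aryl silyl ether; buffering with acetic acid keeps the medium non-basic, so the lactone should neither open nor migrate to the newly freed C5–OH.

Step 11
Reactants: 24 (4S)-4-[4-(benzyloxy)phenyl]-7-ethoxy-5-hydroxy-8-(3-phenylpropanoyl)chroman-2-one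
Product: 25 (4S)-5,7-dihydroxy-4-(4-hydroxyphenyl)-8-(3-phenylpropanoyl)chroman-2-one (CNP0383109.1)
Conditions: BBr3 (5 equiv), C6HMe5 (3 equiv), CH2Cl2, −78 → 0 °C; then H2O, 0 °C
Reagents that add atoms: none
Why: Lewis-acid ether cleavage: the benzyl ether falls at low temperature with pentamethylbenzene trapping the benzyl cation before it can alkylate C6, and the C7 ethyl ether is cleaved with assistance from chelation to the adjacent C8 ketone; at or below 0 °C with a non-basic quench the lactone and the C4 centre should be untouched.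

Compound list
1 | 4-(benzyloxy)benzaldehyde | O=Cc1ccc(OCc2ccccc2)cc1 | starting material
2 | Meldrum's acid (2,2-dimethyl-1,3-dioxane-4,6-dione) | CC1(C)OC(=O)CC(=O)O1 | starting material
3 | 5-[4-(benzyloxy)benzylidene]-2,2-dimethyl-1,3-dioxane-4,6-dione | CC1(C)OC(=O)C(=Cc2ccc(OCc3ccccc3)cc2)C(=O)O1 | intermediate
4 | (trimethylsilyl)acetylene | C#C[Si](C)(C)C | starting material
5 | 5-{(1S)-1-[4-(benzyloxy)phenyl]-3-(trimethylsilyl)prop-2-yn-1-yl}-2,2-dimethyl-1,3-dioxane-4,6-dione | CC1(C)OC(=O)C([C@@H](c2ccc(OCc3ccccc3)cc2)C#C[Si](C)(C)C)C(=O)O1 | intermediate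
6 | (3S)-3-[4-(benzyloxy)phenyl]-5-(trimethylsilyl)pent-4-ynoic acid (silylalkyne acid, not isolated) | O=C(O)C[C@@H](c1ccc(OCc2ccccc2)cc1)C#C[Si](C)(C)C | intermediate
7 | (3R)-3-[4-(benzyloxy)phenyl]pent-4-ynoic acid | O=C(O)C[C@@H](c1ccc(OCc2ccccc2)cc1)C#C | intermediate
8 | dilithium (3S)-3-[4-(benzyloxy)phenyl]-5-oxidopent-4-ynoate (ynolate dianion, not isolated) | [Li+].[Li+].[O-]C(=O)C[C@@H](c1ccc(OCc2ccccc2)cc1)C#C[O-] | intermediate
9 | triisopropylsilyl (3S)-3-[4-(benzyloxy)phenyl]-5-[(triisopropylsilyl)oxy]pent-4-ynoate | CC(C)[Si](C(C)C)(C(C)C)OC(=O)C[C@@H](c1ccc(OCc2ccccc2)cc1)C#CO[Si](C(C)C)(C(C)C)C(C)C | intermediate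
10 | ethyl 3-oxo-5-phenylpentanoate | CCOC(=O)CC(=O)CCc1ccccc1 | starting material
11 | ethyl 2-[2-(2-phenylethyl)-1,3-dioxolan-2-yl]acetate | CCOC(=O)CC1(CCc2ccccc2)OCCO1 | intermediate
12 | potassium 2-[2-(2-phenylethyl)-1,3-dioxolan-2-yl]acetate | [K+].[O-]C(=O)CC1(CCc2ccccc2)OCCO1 | intermediate
13 | ethoxyacetylene | CCOC#C | starting material
14 | 2-[2-(2-phenylethyl)-1,3-dioxolan-2-yl]acetyl chloride (not isolated) | O=C(Cl)CC1(CCc2ccccc2)OCCO1 | intermediate
15 | 2-[2-(2-phenylethyl)-1,3-dioxolan-2-yl]ethen-1-one (ketene, not isolated) | O=C=CC1(CCc2ccccc2)OCCO1 | intermediate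
16 | 3-ethoxy-4-[2-(2-phenylethyl)-1,3-dioxolan-2-yl]cyclobut-2-en-1-one (racemic) | CCOC1=CC(=O)C1C1(CCc2ccccc2)OCCO1 | intermediate
17 | 3-ethoxy-4-[2-(2-phenylethyl)-1,3-dioxolan-2-yl]buta-1,3-dien-1-one (vinylketene, dioxolanyl carbon trans to C2, not isolated) | O=C=C/C(OCC)=C/C1(CCc2ccccc2)OCCO1 | intermediate
18 | triisopropylsilyl (3S)-3-[4-(benzyloxy)phenyl]-3-{3-{1-ethoxy-2-[2-(2-phenylethyl)-1,3-dioxolan-2-yl]ethenyl}-4-oxo-2-[(triisopropylsilyl)oxy]cyclobut-1-en-1-yl}propanoate (vinylcyclobutenone, ring CH centre unassigned, not isolated) | CC(C)[Si](C(C)C)(C(C)C)OC(=O)C[C@@H](c1ccc(OCc2ccccc2)cc1)C1=C(O[Si](C(C)C)(C(C)C)C(C)C)C(C1=O)/C(OCC)=C/C1(CCc2ccccc2)OCCO1 | intermediate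
19 | triisopropylsilyl (3S)-3-[4-(benzyloxy)phenyl]-7-ethoxy-4-(oxomethylidene)-8-[2-(2-phenylethyl)-1,3-dioxolan-2-yl]-5-[(triisopropylsilyl)oxy]octa-5,7-dienoate (dienylketene, cyclisable geometry, not isolated) | CC(C)[Si](C(C)C)(C(C)C)OC(=O)C[C@@H](c1ccc(OCc2ccccc2)cc1)C(=C=O)/C(O[Si](C(C)C)(C(C)C)C(C)C)=C\C(OCC)=C\C1(CCc2ccccc2)OCCO1 | intermediate
20 | triisopropylsilyl (3S)-3-[4-(benzyloxy)phenyl]-3-{4-ethoxy-6-oxo-5-[2-(2-phenylethyl)-1,3-dioxolan-2-yl]-2-[(triisopropylsilyl)oxy]cyclohexa-1,3-dien-1-yl}propanoate (cyclohexadienone, ring CH centre unassigned, not isolated) | CC(C)[Si](C(C)C)(C(C)C)OC(=O)C[C@@H](c1ccc(OCc2ccccc2)cc1)C1=C(O[Si](C(C)C)(C(C)C)C(C)C)C=C(OCC)C(C1=O)C1(CCc2ccccc2)OCCO1 | intermediate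
21 | triisopropylsilyl (3S)-3-[4-(benzyloxy)phenyl]-3-{4-ethoxy-2-hydroxy-3-[2-(2-phenylethyl)-1,3-dioxolan-2-yl]-6-[(triisopropylsilyl)oxy]phenyl}propanoate | CC(C)[Si](C(C)C)(C(C)C)OC(=O)C[C@@H](c1ccc(OCc2ccccc2)cc1)c1c(O[Si](C(C)C)(C(C)C)C(C)C)cc(OCC)c(C2(CCc3ccccc3)OCCO2)c1O | intermediate
22 | (3S)-3-[4-(benzyloxy)phenyl]-3-{4-ethoxy-2-hydroxy-3-(3-phenylpropanoyl)-6-[(triisopropylsilyl)oxy]phenyl}propanoic acid (keto acid, not isolated) | O=C(O)C[C@@H](c1ccc(OCc2ccccc2)cc1)c1c(O[Si](C(C)C)(C(C)C)C(C)C)cc(OCC)c(C(=O)CCc2ccccc2)c1O | intermediate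
23 | (4S)-4-[4-(benzyloxy)phenyl]-7-ethoxy-8-(3-phenylpropanoyl)-5-[(triisopropylsilyl)oxy]chroman-2-one | O=C1C[C@@H](c2ccc(OCc3ccccc3)cc2)c2c(O[Si](C(C)C)(C(C)C)C(C)C)cc(OCC)c(C(=O)CCc3ccccc3)c2O1 | intermediate
24 | (4S)-4-[4-(benzyloxy)phenyl]-7-ethoxy-5-hydroxy-8-(3-phenylpropanoyl)chroman-2-one | O=C1C[C@@H](c2ccc(OCc3ccccc3)cc2)c2c(O)cc(OCC)c(C(=O)CCc3ccccc3)c2O1 | intermediate
25 | (4S)-5,7-dihydroxy-4-(4-hydroxyphenyl)-8-(3-phenylpropanoyl)chroman-2-one | O=C1C[C@@H](c2ccc(O)cc2)c2c(O)cc(O)c(C(=O)CCc3ccccc3)c2O1 | target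

Total step count: 11. Longest linear sequence: 8 steps (steps 1–4 and 8–11); the cyclobutenone branch (steps 5–7) joins at step 8.

Steps most likely to fail

Step 8. The cycloaddition between the vinylketene and the propargylically branched ynol ether may be too slow, so that ketene self-condensation or arrest before the 6π closure takes over; the quaternary dioxolane carbon beside the ring-forming terminus adds to the crowding. The fallback sets out from 10 and comes back at 23, and carries the acyl group one oxidation level lower as a smaller, silyl-protected secondary carbinol. NaBH4 in EtOH reduces 10 to ethyl 3-hydroxy-5-phenylpentanoate F1. Silylation with t-BuMe2SiCl and imidazole gives ethyl 3-[(tert-butyldimethylsilyl)oxy]-5-phenylpentanoate F2, and KOH gives potassium 3-[(tert-butyldimethylsilyl)oxy]-5-phenylpentanoate F3. Oxalyl chloride and then NEt3 with 13 give 4-{1-[(tert-butyldimethylsilyl)oxy]-3-phenylpropyl}-3-ethoxycyclobut-2-en-1-one F4, a diastereomer mixture whose two centres are both erased later. Benzannulation of F4 with 9 under the conditions of step 8 should give the phenol silyl ester F5. Pyridinium p-toluenesulfonate in warm toluene closes the silyloxy lactone F6 without ionising the benzylic silyl ether. HF·pyridine buffered with pyridine removes the alkyl silyl group ahead of the aryl one to give the carbinol lactone F7, and Dess–Martin periodinane oxidises F7 to 23.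

Step 7. The dioxolane may open or undergo β-elimination while the acyl chloride and the ketene are generated beside amine hydrochloride, and the ketene may dimerise before it meets the alkyne. The fallback sets out from 13 and comes back at 16, and generates the same ketene 15 without acyl chloride or base by a Wolff rearrangement. Commercial ethyl 2-oxo-4-phenylbutanoate is ketalised (ethylene glycol, TsOH) to ethyl 2-(2-phenylethyl)-1,3-dioxolane-2-carboxylate F8 and saponified with LiOH to 2-(2-phenylethyl)-1,3-dioxolane-2-carboxylic acid F9. The isobutyl mixed anhydride of F9 reacts with Me3SiCHN2 to give 2-diazo-1-[2-(2-phenylethyl)-1,3-dioxolan-2-yl]ethan-1-one F10. Irradiation of F10 through Pyrex in the presence of excess 13 expels N2, the dioxolanyl carbon migrates, and ketene 15 is trapped as 16.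

Step 4. Metalation of the carboxylate–alkyne pair may be incomplete or unselective because the dianion aggregates, and the silyl ester may be lost during isolation, which would let a free acid add to the ynol ether. The fallback sets out from 7 and comes back at 23, and masks the carboxyl group as a base-inert bicyclic ortho ester. Esterification of 7 with (3-methyloxetan-3-yl)methanol (N,N'-dicyclohexylcarbodiimide, DMAP) gives (3-methyloxetan-3-yl)methyl (3R)-3-[4-(benzyloxy)phenyl]pent-4-ynoate F11. Catalytic BF3·OEt2 rearranges it to 1-{(2R)-2-[4-(benzyloxy)phenyl]but-3-yn-1-yl}-4-methyl-2,6,7-trioxabicyclo[2.2.2]octane F12. LiN(SiMe3)2, LiOOtBu and iPr3SiOTf then act on an ordinary terminal alkyne and give the siloxyalkyne ortho ester F13. Benzannulation of F13 with 16 gives the phenol ortho ester F14, and the acid treatment of step 9 hydrolyses ortho ester and dioxolane and lactonises with release of the triol to give 23.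

Further compounds
F1 | step 8 | ethyl 3-hydroxy-5-phenylpentanoate (racemic) | CCOC(=O)CC(O)CCc1ccccc1
F2 | step 8 | ethyl 3-[(tert-butyldimethylsilyl)oxy]-5-phenylpentanoate (racemic) | CCOC(=O)CC(O[Si](C)(C)C(C)(C)C)CCc1ccccc1
F3 | step 8 | potassium 3-[(tert-butyldimethylsilyl)oxy]-5-phenylpentanoate (racemic) | [K+].[O-]C(=O)CC(O[Si](C)(C)C(C)(C)C)CCc1ccccc1
F4 | step 8 | 4-{1-[(tert-butyldimethylsilyl)oxy]-3-phenylpropyl}-3-ethoxycyclobut-2-en-1-one (diastereomer mixture) | CCOC1=CC(=O)C1C(O[Si](C)(C)C(C)(C)C)CCc1ccccc1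
F5 | step 8 | triisopropylsilyl (3S)-3-[4-(benzyloxy)phenyl]-3-{3-{1-[(tert-butyldimethylsilyl)oxy]-3-phenylpropyl}-4-ethoxy-2-hydroxy-6-[(triisopropylsilyl)oxy]phenyl}propanoate (carbinol epimers) | CC(C)[Si](C(C)C)(C(C)C)OC(=O)C[C@@H](c1ccc(OCc2ccccc2)cc1)c1c(O[Si](C(C)C)(C(C)C)C(C)C)cc(OCC)c(C(O[Si](C)(C)C(C)(C)C)CCc2ccccc2)c1O
F6 | step 8 | (4S)-4-[4-(benzyloxy)phenyl]-8-{1-[(tert-butyldimethylsilyl)oxy]-3-phenylpropyl}-7-ethoxy-5-[(triisopropylsilyl)oxy]chroman-2-one (carbinol epimers) | O=C1C[C@@H](c2ccc(OCc3ccccc3)cc2)c2c(O[Si](C(C)C)(C(C)C)C(C)C)cc(OCC)c(C(O[Si](C)(C)C(C)(C)C)CCc3ccccc3)c2O1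
F7 | step 8 | (4S)-4-[4-(benzyloxy)phenyl]-7-ethoxy-8-(1-hydroxy-3-phenylpropyl)-5-[(triisopropylsilyl)oxy]chroman-2-one (carbinol epimers) | O=C1C[C@@H](c2ccc(OCc3ccccc3)cc2)c2c(O[Si](C(C)C)(C(C)C)C(C)C)cc(OCC)c(C(O)CCc3ccccc3)c2O1
F8 | step 7 | ethyl 2-(2-phenylethyl)-1,3-dioxolane-2-carboxylate | CCOC(=O)C1(CCc2ccccc2)OCCO1
F9 | step 7 | 2-(2-phenylethyl)-1,3-dioxolane-2-carboxylic acid | OC(=O)C1(CCc2ccccc2)OCCO1
F10 | step 7 | 2-diazo-1-[2-(2-phenylethyl)-1,3-dioxolan-2-yl]ethan-1-one | [N-]=[N+]=CC(=O)C1(CCc2ccccc2)OCCO1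
F11 | step 4 | (3-methyloxetan-3-yl)methyl (3R)-3-[4-(benzyloxy)phenyl]pent-4-ynoate | CC1(COC(=O)C[C@@H](c2ccc(OCc3ccccc3)cc2)C#C)COC1
F12 | step 4 | 1-{(2R)-2-[4-(benzyloxy)phenyl]but-3-yn-1-yl}-4-methyl-2,6,7-trioxabicyclo[2.2.2]octane | CC12COC(C[C@@H](c3ccc(OCc4ccccc4)cc3)C#C)(OC1)OC2
F13 | step 4 | 1-{(2S)-2-[4-(benzyloxy)phenyl]-4-[(triisopropylsilyl)oxy]but-3-yn-1-yl}-4-methyl-2,6,7-trioxabicyclo[2.2.2]octane | CC12COC(C[C@@H](c3ccc(OCc4ccccc4)cc3)C#CO[Si](C(C)C)(C(C)C)C(C)C)(OC1)OC2
F14 | step 4 | 1-{(2S)-2-[4-(benzyloxy)phenyl]-2-{4-ethoxy-2-hydroxy-3-[2-(2-phenylethyl)-1,3-dioxolan-2-yl]-6-[(triisopropylsilyl)oxy]phenyl}ethyl}-4-methyl-2,6,7-trioxabicyclo[2.2.2]octane | CC12COC(C[C@@H](c3ccc(OCc4ccccc4)cc3)c3c(O[Si](C(C)C)(C(C)C)C(C)C)cc(OCC)c(C4(CCc5ccccc5)OCCO4)c3O)(OC1)OC2
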